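The cyclobutane is cut across two opposite bonds, C1–C4 and C2–C3 (C1: ring carbon bearing the ester oxygen and the aryl group; C2, C3: the CH2 carbons; C4: the CMe2 carbon). This leaves the silyl enol ether of an aryl methyl ketone (C1=C2) and a methacrylate (C3=C4) whose ester stands in for one C4 methyl. One chiral-Lewis-acid step should join the two alkenes, closing the four-membered ring, forming both bonds and fixing C1; the C4 centre is erased when the ester is reduced to CH3. The feature exploited is the O,aryl-substituted C1 bonded to CMe2 inside the cyclobutane. The naphthazarin is built last.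

Key step: step 2

Assumption: the (S)-oxazaborolidine is written as the catalyst enantiomer that gives the (2S) silyloxy carbon of 4 (R in the target); the sense of induction for this acyclic pair is not established, so it is to be confirmed on alcohol 5 and the (R)-catalyst used if it proves reversed.

Remarks on the design:
* The catalyst acts on the enolate carbon C4, and C1 is fixed only relative to C4 during ring closure. The two diastereomers of 4 should therefore differ in C1 configuration. They must be separated (at 4 or 5) and the enantiomeric purity of 5 measured before C4 becomes CMe2; otherwise the C1 purity would be eroded.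
* Only the ortho-methoxy group conjugates with the cationic carbon; the meta one does not.
* The CH2OH-to-CH3 change is planned as a polar hydride displacement with the silyl ether still in place. A radical at the exocyclic carbon would open the ring to a benzylic α-oxy radical, and a free C1 alkoxide would invite Grob fragmentation of the sulfonate.
* The angelate is installed before the quinone is unmasked. The naphthazarin then forms without any oxidant or Lewis-acid demethylation.

Step 1
Reactants: 1 2',5'-dimethoxyacetophenone
Product: 2 tert-butyl{[1-(2,5-dimethoxyphenyl)ethenyl]oxy}dimethylsilane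
Conditions: t-BuMe2SiOTf (1.2 equiv), Et3N (1.5 equiv), CH2Cl2, 0 °C to rt; NaHCO3 work-up, Et3N-deactivated silica
Reagents that add atoms: tert-butyldimethylsilyl trifluoromethanesulfonate, CC(C)(C)[Si](C)(C)OS(=O)(=O)C(F)(F)F
Why: Soft enolisation and O-silylation of a methyl ketone with a silyl triflate and an amine base should give the only possible enol silane, with no stereocentre formed.

Step 2
Reactants: 2 tert-butyl{[1-(2,5-dimethoxyphenyl)ethenyl]oxy}dimethylsilane; 3 2,2,2-trifluoroethyl methacrylate
Product: 4 2,2,2-trifluoroethyl (1R,2S)-2-[(tert-butyldimethylsilyl)oxy]-2-(2,5-dimethoxyphenyl)-1-methylcyclobutane-1-carboxylate (ester trans to silyloxy)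
Conditions: (S)-3,3-diphenyl-1-(2-methylphenyl)tetrahydro-1H,3H-pyrrolo[1,2-c][1,3,2]oxazaborole (15 mol %) activated with AlBr3 (12 mol %), 3 (2.5 equiv), CH2Cl2, −78 to −40 °C; Et3N quench at −78 °C; chromatography on Et3N-deactivated silica
Reagents that add atoms: none
Why: Proposed new method: the AlBr3-activated oxazaborolidine binds the methacrylate carbonyl, the enol silane CH2 adds to the acrylate CH2 (Mukaiyama–Michael step) to give a catalyst-bound zwitterion made of an aryl-stabilised silyloxocarbenium ion and a boron ester enolate, and the enolate α-carbon then attacks the cationic carbon, so that the C2–C3 and C1–C4 bonds of the cyclobutane form in one flask. The closest known reaction is the Lewis-acid-catalysed stepwise [2+2] cycloaddition of silyl enol ethers with acrylate esters, enantioselective with AlBr3-activated oxazaborolidines; an α-methyl acceptor and an acyclic aryl enol silane lie outside what that reaction has been shown to accept. The ring closes by a 4-exo-trig (enolexo) aldol-type attack. The ester-bearing carbon C4 is controlled by the catalyst, which leaves open only the enolate face on which the tethered cation already sits, and the silyloxy carbon C1 is set relative to C4 in the same closure, the silyloxy group being expected to turn away from the catalyst-bound ester (ester trans to OSi). The step needs C- rather than O-closure and closure faster than silyl transfer to the enolate; the ortho-methoxy group lengthens the life of the cation, the tert-butyldimethylsilyl group resists transfer, and the trifluoroethyl ester raises acceptor reactivity and eases catalyst turnover. Because C1 is fixed only through C4, the cis diastereomer should carry the opposite C1 configuration and is removed by chromatography here or at 5.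

Step 3
Reactants: 4 2,2,2-trifluoroethyl (1R,2S)-2-[(tert-butyldimethylsilyl)oxy]-2-(2,5-dimethoxyphenyl)-1-methylcyclobutane-1-carboxylate
Product: 5 [(1S,2R)-2-[(tert-butyldimethylsilyl)oxy]-2-(2,5-dimethoxyphenyl)-1-methylcyclobutyl]methanol
Conditions: LiAlH4 (1.5 equiv), Et2O, −20 to 0 °C; H2O, 15% NaOH, H2O
Reagents that add atoms: none
Why: Hydride reduction of the activated ester to the primary alcohol should be fast at low temperature, touches no stereocentre, and removes the acceptor so that the donor–acceptor ring can no longer reopen.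

Step 4
Reactants: 5 [(1S,2R)-2-[(tert-butyldimethylsilyl)oxy]-2-(2,5-dimethoxyphenyl)-1-methylcyclobutyl]methanol
Product: 6 [(1S,2R)-2-[(tert-butyldimethylsilyl)oxy]-2-(2,5-dimethoxyphenyl)-1-methylcyclobutyl]methyl methanesulfonate
Conditions: MeSO2Cl (1.5 equiv), Et3N (2 equiv), CH2Cl2, 0 °C
Reagents that add atoms: methanesulfonyl chloride, CS(=O)(=O)Cl
Why: Sulfonylation of a primary alcohol through the sulfene is insensitive to the neopentyl-type environment and leaves the tertiary silyl ether and both stereocentres untouched.

Step 5
Reactants: 6 [(1S,2R)-2-[(tert-butyldimethylsilyl)oxy]-2-(2,5-dimethoxyphenyl)-1-methylcyclobutyl]methyl methanesulfonate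
Product: 7 tert-butyl{[(1R)-1-(2,5-dimethoxyphenyl)-2,2-dimethylcyclobutyl]oxy}dimethylsilane
Conditions: LiBHEt3 (4 equiv), THF, 0 to 50 °C; H2O quench
Reagents that add atoms: none
Why: SN2 hydride displacement of a primary sulfonate by the strongly nucleophilic triethylborohydride is the standard way to turn a CH2OH on a quaternary carbon into CH3, and it makes C4 achiral while C1 is not involved.

Step 6
Reactants: 7 tert-butyl{[(1R)-1-(2,5-dimethoxyphenyl)-2,2-dimethylcyclobutyl]oxy}dimethylsilane
Product: 8 (1R)-1-(2,5-dimethoxyphenyl)-2,2-dimethylcyclobutan-1-ol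
Conditions: Bu4NF (3 equiv), THF, rt to 50 °C; neutral aqueous work-up
Reagents that add atoms: none
Why: Fluoride-driven desilylation cleaves the Si–O bond, not the C–O bond, so the tertiary benzylic carbinol keeps its configuration under non-acidic conditions.

Step 7
Reactants: 9 angelic acid, (2Z)-2-methylbut-2-enoic acid (2 equiv)
Product: 10 angelic anhydride, (2Z)-2-methylbut-2-enoic anhydride
Conditions: DCC (0.5 equiv), CH2Cl2, 0 °C to rt; filtration
Reagents that add atoms: none
Why: Carbodiimide dehydration of a carboxylic acid to its symmetric anhydride needs no nucleophilic catalyst, so the Z double bond should not isomerise.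

Step 8
Reactants: 8 (1R)-1-(2,5-dimethoxyphenyl)-2,2-dimethylcyclobutan-1-ol; 10 angelic anhydride
Product: 12 (1R)-1-(2,5-dimethoxyphenyl)-2,2-dimethylcyclobutyl (2Z)-2-methylbut-2-enoate, via lithium alkoxide 11 (not isolated)
Conditions: LiN(SiMe3)2 (1.1 equiv), THF, −78 to 0 °C; then 10 (1.5 equiv), 0 °C to rt
Reagents that add atoms: none
Why: O-Acylation of a preformed lithium alkoxide by a symmetric anhydride is the way hindered alcohols are angeloylated without amine or pyridine nucleophiles, so the Z geometry and the C1 configuration (no C–O cleavage) should both be kept.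

Step 9
Reactants: 12 (1R)-1-(2,5-dimethoxyphenyl)-2,2-dimethylcyclobutyl (2Z)-2-methylbut-2-enoate
Product: 13 (1R)-1-(3,6-dioxocyclohexa-1,4-dien-1-yl)-2,2-dimethylcyclobutyl (2Z)-2-methylbut-2-enoate
Conditions: (NH4)2Ce(NO3)6 (2.5 equiv), MeCN–H2O 2:1, 0 °C, short reaction time
Reagents that add atoms: water, O
Why: Oxidative demethylation of a hydroquinone dimethyl ether by tetravalent cerium (two one-electron oxidations, water adding to the ring carbons and methanol leaving) should give the benzoquinone while both the unsaturated and the tertiary ester are inert.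

Step 10
Reactants: 14 succinic anhydride
Product: 15 2,5-bis(trimethylsilyloxy)furan
Conditions: Me3SiCl (2.4 equiv), Et3N (2.5 equiv), ZnCl2 (5 mol %), MeCN, rt to 40 °C; pentane extraction, distillation under argon
Reagents that add atoms: chlorotrimethylsilane, C[Si](C)(C)Cl
Why: Double enol silylation of the cyclic anhydride under ZnCl2 catalysis traps its bis-enol form as the aromatic bis(silyloxy)furan.

Step 11
Reactants: 13 (1R)-1-(3,6-dioxocyclohexa-1,4-dien-1-yl)-2,2-dimethylcyclobutyl (2Z)-2-methylbut-2-enoate; 15 2,5-bis(trimethylsilyloxy)furan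
Product: 18 (1R)-1-(5,8-dihydroxy-1,4-dioxo-1,4-dihydronaphthalen-2-yl)-2,2-dimethylcyclobutyl (2Z)-2-methylbut-2-enoate (target), via oxygen-bridged bis(trimethylsilyloxy) cycloadduct 16 (not isolated), via 4a,8a-dihydronaphthalene-1,4,5,8-tetraone tautomer 17 (not isolated)
Conditions: 15 (1.5 equiv), CH2Cl2, −78 °C to rt; then THF–0.1 M HCl, 0 °C
Reagents that add atoms: none
Why: Diels–Alder addition of the electron-rich furan to the unhindered C5=C6 bond of the quinone, collapse of the bis-silyl ketal bridge and double enolisation should give the naphthazarin directly at the correct oxidation level, with C1 untouched.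

Compound list
1 | 2',5'-dimethoxyacetophenone | CC(=O)c1cc(OC)ccc1OC | starting material
2 | tert-butyl{[1-(2,5-dimethoxyphenyl)ethenyl]oxy}dimethylsilane | C=C(O[Si](C)(C)C(C)(C)C)c1cc(OC)ccc1OC | intermediate
3 | 2,2,2-trifluoroethyl methacrylate | C=C(C)C(=O)OCC(F)(F)F | starting material
4 | 2,2,2-trifluoroethyl (1R,2S)-2-[(tert-butyldimethylsilyl)oxy]-2-(2,5-dimethoxyphenyl)-1-methylcyclobutane-1-carboxylate | CC(C)(C)[Si](C)(C)O[C@]1(c2cc(OC)ccc2OC)CC[C@@]1(C)C(=O)OCC(F)(F)F | intermediate
5 | [(1S,2R)-2-[(tert-butyldimethylsilyl)oxy]-2-(2,5-dimethoxyphenyl)-1-methylcyclobutyl]methanol | CC(C)(C)[Si](C)(C)O[C@]1(c2cc(OC)ccc2OC)CC[C@@]1(C)CO | intermediate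
6 | [(1S,2R)-2-[(tert-butyldimethylsilyl)oxy]-2-(2,5-dimethoxyphenyl)-1-methylcyclobutyl]methyl methanesulfonate | CC(C)(C)[Si](C)(C)O[C@]1(c2cc(OC)ccc2OC)CC[C@@]1(C)COS(C)(=O)=O | intermediate
7 | tert-butyl{[(1R)-1-(2,5-dimethoxyphenyl)-2,2-dimethylcyclobutyl]oxy}dimethylsilane | CC(C)(C)[Si](C)(C)O[C@]1(c2cc(OC)ccc2OC)CCC1(C)C | intermediate
8 | (1R)-1-(2,5-dimethoxyphenyl)-2,2-dimethylcyclobutan-1-ol | O[C@]1(c2cc(OC)ccc2OC)CCC1(C)C | intermediate
9 | angelic acid, (2Z)-2-methylbut-2-enoic acid | C/C=C(/C)C(=O)O | starting material
10 | angelic anhydride, (2Z)-2-methylbut-2-enoic anhydride | C/C=C(/C)C(=O)OC(=O)/C(C)=C\C | intermediate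
11 | lithium (1R)-1-(2,5-dimethoxyphenyl)-2,2-dimethylcyclobutan-1-olate | [Li+].[O-][C@]1(c2cc(OC)ccc2OC)CCC1(C)C | intermediate
12 | (1R)-1-(2,5-dimethoxyphenyl)-2,2-dimethylcyclobutyl (2Z)-2-methylbut-2-enoate | C/C=C(/C)C(=O)O[C@]1(c2cc(OC)ccc2OC)CCC1(C)C | intermediate
13 | (1R)-1-(3,6-dioxocyclohexa-1,4-dien-1-yl)-2,2-dimethylcyclobutyl (2Z)-2-methylbut-2-enoate | C/C=C(/C)C(=O)O[C@]1(C2=CC(=O)C=CC2=O)CCC1(C)C | intermediate
14 | succinic anhydride | O=C1CCC(=O)O1 | starting material
15 | 2,5-bis(trimethylsilyloxy)furan | C[Si](C)(C)Oc1ccc(O[Si](C)(C)C)o1 | intermediate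
16 | (1R)-1-[5,8-epoxy-1,4-dioxo-5,8-bis(trimethylsilyloxy)-1,4,4a,5,8,8a-hexahydronaphthalen-2-yl]-2,2-dimethylcyclobutyl (2Z)-2-methylbut-2-enoate (mixture of diastereomers at the four new ring carbons, left undefined) | C/C=C(/C)C(=O)O[C@]1(C2=CC(=O)C3C(C2=O)C2(O[Si](C)(C)C)C=CC3(O[Si](C)(C)C)O2)CCC1(C)C | intermediate
17 | (1R)-2,2-dimethyl-1-(1,4,5,8-tetraoxo-1,4,4a,5,8,8a-hexahydronaphthalen-2-yl)cyclobutyl (2Z)-2-methylbut-2-enoate (ring-fusion carbons undefined) | C/C=C(/C)C(=O)O[C@]1(C2=CC(=O)C3C(C2=O)C(=O)C=CC3=O)CCC1(C)C | intermediate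
18 | (1R)-1-(5,8-dihydroxy-1,4-dioxo-1,4-dihydronaphthalen-2-yl)-2,2-dimethylcyclobutyl (2Z)-2-methylbut-2-enoate | C/C=C(/C)C(=O)O[C@]1(C2=CC(=O)c3c(O)ccc(O)c3C2=O)CCC1(C)C | target

Total step count: 11 (nine on the main line, plus the preparations of 10 and 15).
Longest linear sequence: 9 steps (steps 1, 2, 3, 4, 5, 6, 8, 9, 11).

Steps most likely to fail

Step 2. Ring closure between two fully substituted carbons may be slower than silyl transfer to the enolate (open-chain keto ester), or may proceed with poor facial or diastereo-control. The fallback sets out from enol silane 2 and returns at 4. Compound 2 is combined, under the same AlBr3-activated oxazaborolidine, with purchased 2,2,2-trifluoroethyl acrylate, the acceptor for which this enantioselective cycloaddition is established. Closure then occurs at a secondary enolate carbon and should give 2,2,2-trifluoroethyl (1R,2R)-2-[(tert-butyldimethylsilyl)oxy]-2-(2,5-dimethoxyphenyl)cyclobutane-1-carboxylate F1, with the silyloxy-bearing carbon already fixed. The missing methyl is then added by ester enolate alkylation (LiN(iPr)2, THF, −78 °C; MeI, DMPU, kept below −60 °C so that the enolate expels neither silanolate nor trifluoroethoxide). This should give 4 together with its epimer at the ester carbon, 2,2,2-trifluoroethyl (1S,2S)-2-[(tert-butyldimethylsilyl)oxy]-2-(2,5-dimethoxyphenyl)-1-methylcyclobutane-1-carboxylate F2. F2 is separated and 4 continues with step 3.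

Step 8. O-Acylation of the very hindered tertiary alkoxide may be slow, and γ-deprotonation of the anhydride may then cause Z-to-E isomerisation or deconjugation. The fallback sets out from alcohol 8 and returns at 12, building the double bond after the C–O bond. Esterification of 8 with 2-[bis(2,2,2-trifluoroethoxy)phosphoryl]propanoic acid and DCC in CH2Cl2 (acyl transfer through the derived phosphonoketene, which hindered alcohols accept) should give (1R)-1-(2,5-dimethoxyphenyl)-2,2-dimethylcyclobutyl 2-[bis(2,2,2-trifluoroethoxy)phosphoryl]propanoate F3 as a mixture of epimers at the phosphonate carbon. Still–Gennari olefination (KN(SiMe3)2, 18-crown-6, THF, −78 °C; acetaldehyde), which is Z-selective for α-methyl phosphonates, should then deliver angelate 12.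

Step 5. Hydride displacement at the neopentyl-type carbon may stall. The competing processes are S–O cleavage back to 5, aryl ether demethylation on prolonged heating, participation of the cis ortho-methoxy oxygen, and ionisation with ring expansion. The fallback sets out from alcohol 5 and returns at 7, removing the oxygen at the aldehyde level. Dess–Martin oxidation (NaHCO3, CH2Cl2) should give (1R,2S)-2-[(tert-butyldimethylsilyl)oxy]-2-(2,5-dimethoxyphenyl)-1-methylcyclobutane-1-carbaldehyde F4, used crude. Hydrazine hydrate in EtOH should give its (E)-hydrazone F5. KOtBu in DMSO/t-BuOH at rt (Wolff–Kishner reduction) should then give 7. Anionic, protic conditions are chosen because a radical at this carbon would open the cyclobutane.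

Further compounds
F1 | step 2 | 2,2,2-trifluoroethyl (1R,2R)-2-[(tert-butyldimethylsilyl)oxy]-2-(2,5-dimethoxyphenyl)cyclobutane-1-carboxylate | CC(C)(C)[Si](C)(C)O[C@]1(c2cc(OC)ccc2OC)CC[C@H]1C(=O)OCC(F)(F)F
F2 | step 2 | 2,2,2-trifluoroethyl (1S,2S)-2-[(tert-butyldimethylsilyl)oxy]-2-(2,5-dimethoxyphenyl)-1-methylcyclobutane-1-carboxylate | CC(C)(C)[Si](C)(C)O[C@]1(c2cc(OC)ccc2OC)CC[C@]1(C)C(=O)OCC(F)(F)F
F3 | step 8 | (1R)-1-(2,5-dimethoxyphenyl)-2,2-dimethylcyclobutyl 2-[bis(2,2,2-trifluoroethoxy)phosphoryl]propanoate (epimers at the phosphonate carbon) | CC(C(=O)O[C@]1(c2cc(OC)ccc2OC)CCC1(C)C)P(=O)(OCC(F)(F)F)OCC(F)(F)F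
F4 | step 5 | (1R,2S)-2-[(tert-butyldimethylsilyl)oxy]-2-(2,5-dimethoxyphenyl)-1-methylcyclobutane-1-carbaldehyde | CC(C)(C)[Si](C)(C)O[C@]1(c2cc(OC)ccc2OC)CC[C@@]1(C)C=O
F5 | step 5 | (E)-hydrazone of aldehyde F4 | CC(C)(C)[Si](C)(C)O[C@]1(c2cc(OC)ccc2OC)CC[C@@]1(C)/C=N/N
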